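**Plan**
Retrosynthetic cuts, in order: (a) C1 of the pyran (C8a–C1, C1–O2) of the quinone methide half; (b) the carbocycle C4a–C5–C6–C7–C8–C8a of that half, taken back to a cyclobutenone (C8, C8a, C4a, C5) plus the two carbons (C7, C6) of a siloxyalkyne that already carries the ethane-1,1-diyl bridge and the complete dihydroisocoumarin; (c) the bridge–C7′ aryl bond; (d) the lactone O–C3′ bond and C8a′–C1′.
Enabling feature: C7, the ring carbon that bears the bridge, lies between the two oxygenated carbons C6 and C8 of a fully substituted six-membered ring, and C8a is its only CH; a cyclobutenone/ynol ether ring expansion delivers exactly this 1,3-dioxygen pattern with a carbon substituent in between, with fixed regiochemistry.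
Forward: bromoarene 14 → side chain → trans-lactone 20 → bridge alkyne 24 → siloxyalkyne 27; alkyne 6 → cyclobutenone 8; 8 + 27 → hexasubstituted phenol 32 (four-membered ring expanded to six, halves joined); desilylation, demethylation, pyran closure to the quinone methide.
Stereochemistry: C4 and C4′ from SN2 opening of (2S,3S)-2,3-dimethyloxirane; C3 and C3′ by Mitsunobu inversion; the bridge carbon from (S)-but-3-yn-2-ol through two anti-SN2′ displacements; the key step creates no stereocentre and touches none.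

Key step: step 18

Remark: compounds 1, 2, 9 and 12 are taken as purchasable, and the target is handled as the ortho-quinone methide tautomer written in the given SMILES.

**Step 1**
Reactants: 1 (2S,3S)-2,3-dimethyloxirane; 2 1-propynyllithium
Product: 3 (2S,3S)-3-methylhex-4-yn-2-ol
Conditions: 2, THF, −78 °C; BF3·OEt2; then 1, −78 °C; H2O
Reagents that add atoms: none
Why: BF3-promoted SN2 opening of the C2-symmetric epoxide by the alkynyllithium (both carbons are equivalent) should invert the attacked carbon, which fixes the future C4 as S, while the carbinol carbon stays S (erythro).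

**Step 2**
Reactants: 3 (2S,3S)-3-methylhex-4-yn-2-ol
Product: 4 (2R,3S)-3-methylhex-4-yn-2-yl 4-nitrobenzoate
Conditions: 4-nitrobenzoic acid, PPh3, DIAD, THF, 0 °C → rt
Reagents that add atoms: 4-nitrobenzoic acid, O=C(O)c1ccc(cc1)[N+](=O)[O-]
Why: Mitsunobu esterification should go with SN2 inversion at the carbinol carbon (S → R), giving the threo relationship that becomes the trans-3,4-dimethyl pyran.

**Step 3**
Reactants: 4 (2R,3S)-3-methylhex-4-yn-2-yl 4-nitrobenzoate
Product: 5 (2R,3S)-3-methylhex-4-yn-2-ol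
Conditions: K2CO3 (cat.), MeOH, rt
Reagents that add atoms: none
Why: Base-catalysed transesterification cleaves the acyl–oxygen bond, so the alcohol should be released with both stereocentres unchanged.

**Step 4**
Reactants: 5 (2R,3S)-3-methylhex-4-yn-2-ol
Product: 6 tert-butyl(dimethyl){[(2R,3S)-3-methylhex-4-yn-2-yl]oxy}silane
Conditions: TBSCl, imidazole, DMF, rt
Reagents that add atoms: tert-butyldimethylsilyl chloride, CC(C)(C)[Si](C)(C)Cl
Why: Standard silylation of a secondary alcohol; the TBS ether should survive the acylating ketene conditions and the later thermolysis.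

**Step 5**
Reactants: 6 tert-butyl(dimethyl){[(2R,3S)-3-methylhex-4-yn-2-yl]oxy}silane
Product: 7 3-[(2S,3R)-3-{[tert-butyl(dimethyl)silyl]oxy}butan-2-yl]-4,4-dichloro-2-methylcyclobut-2-en-1-one
Conditions: Cl3CCOCl, zinc–copper couple, Et2O/DME, rt → 35 °C
Reagents that add atoms: trichloroacetyl chloride, ClC(Cl)(Cl)C(Cl)=O
Why: Ketene–alkyne [2+2] cycloaddition of dichloroketene; its carbonyl carbon should bond to the less hindered methyl-bearing alkyne carbon and the CCl2 carbon to the carbon carrying the branched chain (which better carries the positive charge of the asynchronous transition state), placing the methyl at C2.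

**Step 6**
Reactants: 7 3-[(2S,3R)-3-{[tert-butyl(dimethyl)silyl]oxy}butan-2-yl]-4,4-dichloro-2-methylcyclobut-2-en-1-one
Product: 8 3-[(2S,3R)-3-{[tert-butyl(dimethyl)silyl]oxy}butan-2-yl]-2-methylcyclobut-2-en-1-one
Conditions: Zn dust, AcOH, TMEDA, EtOH, 0 °C
Reagents that add atoms: none
Why: Buffered zinc reduction of the α,α-dichloroketone should remove both chlorines without opening the strained enone or cleaving the silyl ether.

**Step 7**
Reactants: 9 (S)-but-3-yn-2-ol
Product: 10 (S)-but-3-yn-2-yl methanesulfonate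
Conditions: MsCl, Et3N, CH2Cl2, −78 → 0 °C
Reagents that add atoms: methanesulfonyl chloride, CS(=O)(=O)Cl
Why: O-sulfonylation does not touch the stereocentre and turns the hydroxyl into a leaving group for SN2′ displacement.

**Step 8**
Reactants: 10 (S)-but-3-yn-2-yl methanesulfonate
Product: 11 (aR)-1-bromobuta-1,2-diene
Conditions: LiBr, CuBr, THF, rt (used as a cold solution)
Reagents that add atoms: lithium bromide, [Li+].[Br-]
Why: Bromocuprate displacement of a propargylic sulfonate runs anti-SN2′, so the (S) centre should be converted into the (aR) allene axis.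

**Step 9**
Reactants: 12 1-bromo-3,5-dimethoxybenzene
Product: 13 2-bromo-4,6-dimethoxybenzaldehyde
Conditions: POCl3, DMF, 0 → 90 °C; aq NaOAc
Reagents that add atoms: N,N-dimethylformamide, CN(C)C=O; water, O
Why: Vilsmeier–Haack formylation should go para to one methoxy group and ortho to the other, the position between the two methoxy groups being flanked on both sides.

**Step 10**
Reactants: 13 2-bromo-4,6-dimethoxybenzaldehyde
Product: 14 1-bromo-3,5-dimethoxy-2-methylbenzene
Conditions: N2H4·H2O, KOH, diethylene glycol, 130 → 195 °C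
Reagents that add atoms: none
Why: Wolff–Kishner reduction takes the aryl aldehyde to the methyl group; the electron-rich aryl bromide and the methyl ethers should be inert.

**Step 11**
Reactants: 14 1-bromo-3,5-dimethoxy-2-methylbenzene; 1 (2S,3S)-2,3-dimethyloxirane
Product: 16 (2S,3S)-3-(3,5-dimethoxy-2-methylphenyl)butan-2-ol, via aryl Grignard reagent 15 (not isolated)
Conditions: Mg, THF, reflux; CuBr·SMe2 (10 mol %), then 1, −30 → 0 °C; cold dilute aq HCl
Reagents that add atoms: none
Why: Copper-catalysed SN2 opening of the symmetric epoxide by the aryl Grignard reagent should invert the attacked carbon, setting C4′ (S), and leave the carbinol S.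

**Step 12**
Reactants: 16 (2S,3S)-3-(3,5-dimethoxy-2-methylphenyl)butan-2-ol
Product: 17 (2S,3S)-3-(2-bromo-3,5-dimethoxy-6-methylphenyl)butan-2-ol
Conditions: NBS, MeCN, 0 °C
Reagents that add atoms: N-bromosuccinimide, O=C1CCC(=O)N1Br
Why: Electrophilic bromination with NBS in acetonitrile is para-selective for anisoles, so it should take the position para to the 3-methoxy group and not the doubly flanked site between the methoxy groups.

**Step 13**
Reactants: 17 (2S,3S)-3-(2-bromo-3,5-dimethoxy-6-methylphenyl)butan-2-ol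
Product: 19 2-[(2S,3S)-3-hydroxybutan-2-yl]-4,6-dimethoxy-3-methylbenzoic acid, via aryllithium alkoxide 18 (not isolated)
Conditions: n-BuLi (2.2 equiv), THF, −78 °C; CO2; 1 M aq HCl to pH 3, 0 °C
Reagents that add atoms: carbon dioxide, O=C=O
Why: Alkoxide formation followed by bromine–lithium exchange and carboxylation; the di-ortho-substituted benzoic acid resists acyl substitution, so the hydroxy acid should stay open on cold acidification.

**Step 14**
Reactants: 19 2-[(2S,3S)-3-hydroxybutan-2-yl]-4,6-dimethoxy-3-methylbenzoic acid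
Product: 20 (3R,4S)-6,8-dimethoxy-3,4,5-trimethyl-3,4-dihydro-1H-isochromen-1-one
Conditions: PPh3, DIAD, toluene (0.01 M), 0 °C → rt
Reagents that add atoms: none
Why: Mitsunobu lactonization: the carboxylate displaces the alkoxyphosphonium group in a 6-exo-tet SN2 step, so C3′ should be inverted to R and the 3,4-dimethyl groups end up trans.

**Step 15**
Reactants: 20 (3R,4S)-6,8-dimethoxy-3,4,5-trimethyl-3,4-dihydro-1H-isochromen-1-one
Product: 21 (3R,4S)-7-iodo-6,8-dimethoxy-3,4,5-trimethyl-3,4-dihydro-1H-isochromen-1-one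
Conditions: NIS, TFA (cat.), MeCN, rt
Reagents that add atoms: N-iodosuccinimide, O=C1CCC(=O)N1I
Why: Electrophilic iodination can only occur at C7′, the one unsubstituted arene carbon, which is ortho to both methoxy groups and meta to the carbonyl.

**Step 16**
Reactants: 21 (3R,4S)-7-iodo-6,8-dimethoxy-3,4,5-trimethyl-3,4-dihydro-1H-isochromen-1-one; 11 (aR)-1-bromobuta-1,2-diene
Product: 24 (3R,4S)-7-[(2S)-but-3-yn-2-yl]-6,8-dimethoxy-3,4,5-trimethyl-3,4-dihydro-1H-isochromen-1-one, via arylmagnesium chloride 22 (not isolated), via arylcopper reagent 23 (not isolated)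
Conditions: i-PrMgCl·LiCl, THF, −20 °C; CuBr·SMe2, LiBr, −60 °C; then 11, −60 → −20 °C
Reagents that add atoms: none
Why: Iodine–magnesium exchange should outpace attack on the hindered lactone, and the arylcopper reagent should substitute the bromoallene in the anti-SN2′ (1,3) mode, which transfers the axial chirality of 11 to the new bridge stereocentre (S in 24).

**Step 17**
Reactants: 24 (3R,4S)-7-[(2S)-but-3-yn-2-yl]-6,8-dimethoxy-3,4,5-trimethyl-3,4-dihydro-1H-isochromen-1-one
Product: 27 (3R,4S)-6,8-dimethoxy-3,4,5-trimethyl-7-[(2S)-4-{[tri(propan-2-yl)silyl]oxy}but-3-yn-2-yl]-3,4-dihydro-1H-isochromen-1-one, via lithium acetylide 25 (not isolated), via lithium ynolate 26 (not isolated)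
Conditions: LiHMDS, THF, −78 °C; t-BuOOLi (from t-BuOOH and LiHMDS), −78 → 0 °C; TIPSOTf, −78 °C
Reagents that add atoms: tert-butyl hydroperoxide (as its lithium salt), CC(C)(C)OO; triisopropylsilyl trifluoromethanesulfonate, CC(C)[Si](C(C)C)(C(C)C)OS(=O)(=O)C(F)(F)F
Why: Electrophilic oxygenation of the lithium acetylide by lithium tert-butyl peroxide gives the ynolate, which the bulky silyl triflate should trap on oxygen; LiHMDS is non-nucleophilic toward the lactone and too weak to remove the benzylic hydrogen of the bridge.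

**Step 18**
Reactants: 8 3-[(2S,3R)-3-{[tert-butyl(dimethyl)silyl]oxy}butan-2-yl]-2-methylcyclobut-2-en-1-one; 27 (3R,4S)-6,8-dimethoxy-3,4,5-trimethyl-7-[(2S)-4-{[tri(propan-2-yl)silyl]oxy}but-3-yn-2-yl]-3,4-dihydro-1H-isochromen-1-one
Product: 32 (3R,4S)-7-[(1R)-1-{4-[(2S,3R)-3-{[tert-butyl(dimethyl)silyl]oxy}butan-2-yl]-6-hydroxy-3-methyl-2-{[tri(propan-2-yl)silyl]oxy}phenyl}ethyl]-6,8-dimethoxy-3,4,5-trimethyl-3,4-dihydro-1H-isochromen-1-one, via vinylketene 28 (not isolated), via 2-vinylcyclobutenone 29 (not isolated), via dienylketene 30 (not isolated), via cyclohexa-2,4-dienone 31 (not isolated)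
Conditions: 8 (1.3 equiv), toluene, 80 °C, then 110 °C
Reagents that add atoms: none
Why: Heating opens cyclobutenone 8 (4π) to vinylketene 28, which adds the electron-rich siloxyalkyne 27 in a [2+2] to give 2-vinylcyclobutenone 29; this four-membered ring opens again (4π) to dienylketene 30, whose 6π-electrocyclization gives dienone 31 and, after tautomerization, phenol 32, so the four ring carbons of 8 and the two alkyne carbons become the six-membered ring. The closest known reaction type is the Danheiser benzannulation of cyclobutenones with trialkylsilyloxyalkynes. The six-membered ring closes by thermal disrotatory 6π-electrocyclization (C8–C8a bond), and the transient four-membered ring by ketene–alkyne [2+2] cycloaddition. No stereocentre is formed, and the five existing ones lie outside the reacting π-systems and are not enolizable under these neutral conditions, so they should be carried through unchanged. The step needs regiocontrol, which the polarization of the ynol ether secures: the ketene carbonyl carbon bonds to the alkyne carbon remote from oxygen, so the bridge carbon lands on C7 between C8–OH and C6–OTIPS, while the methyl (C5) and the side chain (C4a) are fixed by their positions on 8. The free phenol that arises from the cyclobutenone carbonyl sits next to C8a, the only unsubstituted ring carbon, which is where the last carbon is introduced in step 21.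

**Step 19**
Reactants: 32 benzannulation product (silyl-protected)
Product: 33 (3R,4S)-7-[(1S)-1-{2,6-dihydroxy-4-[(2S,3R)-3-hydroxybutan-2-yl]-3-methylphenyl}ethyl]-6,8-dimethoxy-3,4,5-trimethyl-3,4-dihydro-1H-isochromen-1-one
Conditions: TBAF, AcOH, THF, rt → 45 °C
Reagents that add atoms: none
Why: Buffered fluoride should cleave the aryl TIPS ether and the secondary TBS ether while keeping the medium mild enough for the lactone and the resorcinol (the bridge descriptor changes from R to S only because CIP priorities change).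

**Step 20**
Reactants: 33 desilylated bis-methyl ether
Product: 34 (3R,4S)-7-[(1S)-1-{2,6-dihydroxy-4-[(2S,3R)-3-hydroxybutan-2-yl]-3-methylphenyl}ethyl]-6,8-dihydroxy-3,4,5-trimethyl-3,4-dihydro-1H-isochromen-1-one
Conditions: BBr3, CH2Cl2, −78 → 0 °C; H2O
Reagents that add atoms: none
Why: Lewis-acid cleavage of the two aryl methyl ethers (the one peri to the lactone carbonyl is chelation-assisted) should leave the lactone, the secondary alcohol and the stereocentres intact at low temperature.

**Step 21**
Reactants: 34 pentahydroxy seco compound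
Product: 35 dicitrinone H
Conditions: HC(OEt)3, TFA, 0 °C → rt; then 1 M aq HCl
Reagents that add atoms: triethyl orthoformate, CCOC(OCC)OCC
Why: Acid-mediated formylation by the orthoformate can only take C8a, the single unsubstituted arene carbon and ortho/para to the two hydroxyls of that ring; the (3R)-hydroxyl should then capture the diethoxymethyl group and loss of ethanol gives the quinone methide, the established closure for this class of isochromene quinone methides, with the aqueous acid returning any orthoformate bound to phenols.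

**Compound list**
1 | (2S,3S)-2,3-dimethyloxirane | C[C@@H]1O[C@H]1C | starting material
2 | 1-propynyllithium | [Li]C#CC | starting material
3 | (2S,3S)-3-methylhex-4-yn-2-ol | CC#C[C@H](C)[C@H](C)O | intermediate
4 | (2R,3S)-3-methylhex-4-yn-2-yl 4-nitrobenzoate | CC#C[C@H](C)[C@@H](C)OC(=O)c1ccc(cc1)[N+](=O)[O-] | intermediate
5 | (2R,3S)-3-methylhex-4-yn-2-ol | CC#C[C@H](C)[C@@H](C)O | intermediate
6 | tert-butyl(dimethyl){[(2R,3S)-3-methylhex-4-yn-2-yl]oxy}silane | CC#C[C@H](C)[C@@H](C)O[Si](C)(C)C(C)(C)C | intermediate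
7 | 3-[(2S,3R)-3-{[tert-butyl(dimethyl)silyl]oxy}butan-2-yl]-4,4-dichloro-2-methylcyclobut-2-en-1-one | CC1=C([C@H](C)[C@@H](C)O[Si](C)(C)C(C)(C)C)C(Cl)(Cl)C1=O | intermediate
8 | 3-[(2S,3R)-3-{[tert-butyl(dimethyl)silyl]oxy}butan-2-yl]-2-methylcyclobut-2-en-1-one | CC1=C([C@H](C)[C@@H](C)O[Si](C)(C)C(C)(C)C)CC1=O | intermediate
9 | (S)-but-3-yn-2-ol | C#C[C@H](C)O | starting material
10 | (S)-but-3-yn-2-yl methanesulfonate | C#C[C@H](C)OS(C)(=O)=O | intermediate
11 | (aR)-1-bromobuta-1,2-diene | [H]C(Br)=[C@@]=C([H])C | intermediate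
12 | 1-bromo-3,5-dimethoxybenzene | COc1cc(OC)cc(Br)c1 | starting material
13 | 2-bromo-4,6-dimethoxybenzaldehyde | COc1cc(OC)c(C=O)c(Br)c1 | intermediate
14 | 1-bromo-3,5-dimethoxy-2-methylbenzene | COc1cc(OC)c(C)c(Br)c1 | intermediate
15 | (3,5-dimethoxy-2-methylphenyl)magnesium bromide (aryl Grignard reagent) | COc1cc(OC)c(C)c([Mg]Br)c1 | intermediate
16 | (2S,3S)-3-(3,5-dimethoxy-2-methylphenyl)butan-2-ol | COc1cc(OC)c(C)c(c1)[C@H](C)[C@H](C)O | intermediate
17 | (2S,3S)-3-(2-bromo-3,5-dimethoxy-6-methylphenyl)butan-2-ol | COc1cc(OC)c(C)c(c1Br)[C@H](C)[C@H](C)O | intermediate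
18 | aryllithium alkoxide (dilithio form of 17 after exchange) | COc1cc(OC)c(C)c(c1[Li])[C@H](C)[C@H](C)O[Li] | intermediate
19 | 2-[(2S,3S)-3-hydroxybutan-2-yl]-4,6-dimethoxy-3-methylbenzoic acid | COc1cc(OC)c(C)c(c1C(=O)O)[C@H](C)[C@H](C)O | intermediate
20 | (3R,4S)-6,8-dimethoxy-3,4,5-trimethyl-3,4-dihydro-1H-isochromen-1-one | COc1cc(OC)c(C)c2c1C(=O)O[C@H](C)[C@H]2C | intermediate
21 | (3R,4S)-7-iodo-6,8-dimethoxy-3,4,5-trimethyl-3,4-dihydro-1H-isochromen-1-one | COc1c(I)c(OC)c(C)c2c1C(=O)O[C@H](C)[C@H]2C | intermediate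
22 | arylmagnesium chloride from 21 | COc1c([Mg]Cl)c(OC)c(C)c2c1C(=O)O[C@H](C)[C@H]2C | intermediate
23 | arylcopper reagent from 22 | COc1c([Cu])c(OC)c(C)c2c1C(=O)O[C@H](C)[C@H]2C | intermediate
24 | (3R,4S)-7-[(2S)-but-3-yn-2-yl]-6,8-dimethoxy-3,4,5-trimethyl-3,4-dihydro-1H-isochromen-1-one | C#C[C@H](C)c1c(OC)c(C)c2c(c1OC)C(=O)O[C@H](C)[C@H]2C | intermediate
25 | lithium acetylide of 24 | [Li]C#C[C@H](C)c1c(OC)c(C)c2c(c1OC)C(=O)O[C@H](C)[C@H]2C | intermediate
26 | lithium ynolate from 25 | [Li]OC#C[C@H](C)c1c(OC)c(C)c2c(c1OC)C(=O)O[C@H](C)[C@H]2C | intermediate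
27 | (3R,4S)-6,8-dimethoxy-3,4,5-trimethyl-7-[(2S)-4-{[tri(propan-2-yl)silyl]oxy}but-3-yn-2-yl]-3,4-dihydro-1H-isochromen-1-one | CC(C)[Si](C(C)C)(C(C)C)OC#C[C@H](C)c1c(OC)c(C)c2c(c1OC)C(=O)O[C@H](C)[C@H]2C | intermediate
28 | vinylketene from 8: 3-[(2S,3R)-3-{[tert-butyl(dimethyl)silyl]oxy}butan-2-yl]-2-methylbuta-1,3-dien-1-one | O=C=C(C)C(=C)[C@H](C)[C@@H](C)O[Si](C)(C)C(C)(C)C | intermediate
29 | 2-vinylcyclobutenone ([2+2] adduct of 28 and 27, ring carbon C4 unassigned) | O=C1C([C@H](C)c2c(OC)c(C)c3c(c2OC)C(=O)O[C@H](C)[C@H]3C)=C(O[Si](C(C)C)(C(C)C)C(C)C)C1(C)C(=C)[C@H](C)[C@@H](C)O[Si](C)(C)C(C)(C)C | intermediate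
30 | dienylketene (ring-opened 29) | O=C=C([C@H](C)c1c(OC)c(C)c2c(c1OC)C(=O)O[C@H](C)[C@H]2C)C(O[Si](C(C)C)(C(C)C)C(C)C)=C(C)C(=C)[C@H](C)[C@@H](C)O[Si](C)(C)C(C)(C)C | intermediate
31 | cyclohexa-2,4-dienone (electrocyclization product of 30) | O=C1CC([C@H](C)[C@@H](C)O[Si](C)(C)C(C)(C)C)=C(C)C(O[Si](C(C)C)(C(C)C)C(C)C)=C1[C@H](C)c2c(OC)c(C)c3c(c2OC)C(=O)O[C@H](C)[C@H]3C | intermediate
32 | (3R,4S)-7-[(1R)-1-{4-[(2S,3R)-3-{[tert-butyl(dimethyl)silyl]oxy}butan-2-yl]-6-hydroxy-3-methyl-2-{[tri(propan-2-yl)silyl]oxy}phenyl}ethyl]-6,8-dimethoxy-3,4,5-trimethyl-3,4-dihydro-1H-isochromen-1-one | Oc1cc([C@H](C)[C@@H](C)O[Si](C)(C)C(C)(C)C)c(C)c(O[Si](C(C)C)(C(C)C)C(C)C)c1[C@H](C)c2c(OC)c(C)c3c(c2OC)C(=O)O[C@H](C)[C@H]3C | intermediate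
33 | (3R,4S)-7-[(1S)-1-{2,6-dihydroxy-4-[(2S,3R)-3-hydroxybutan-2-yl]-3-methylphenyl}ethyl]-6,8-dimethoxy-3,4,5-trimethyl-3,4-dihydro-1H-isochromen-1-one | Oc1cc([C@H](C)[C@@H](C)O)c(C)c(O)c1[C@H](C)c2c(OC)c(C)c3c(c2OC)C(=O)O[C@H](C)[C@H]3C | intermediate
34 | (3R,4S)-7-[(1S)-1-{2,6-dihydroxy-4-[(2S,3R)-3-hydroxybutan-2-yl]-3-methylphenyl}ethyl]-6,8-dihydroxy-3,4,5-trimethyl-3,4-dihydro-1H-isochromen-1-one | Oc1cc([C@H](C)[C@@H](C)O)c(C)c(O)c1[C@H](C)c2c(O)c(C)c3c(c2O)C(=O)O[C@H](C)[C@H]3C | intermediate
35 | dicitrinone H: (3R,4S)-7-[(1R)-1-[(3R,4S)-6-hydroxy-3,4,5-trimethyl-8-oxo-4,8-dihydro-3H-isochromen-7-yl]ethyl]-6,8-dihydroxy-3,4,5-trimethyl-3,4-dihydro-1H-isochromen-1-one | CC1=C2C(=CO[C@H](C)[C@H]2C)C(=O)C([C@H](C)c2c(O)c(C)c3c(c2O)C(=O)O[C@H](C)[C@H]3C)=C1O | target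

**Step count and risks**
Total: 21 steps. Longest linear sequence: 13 steps (steps 9–21, from 12).

Most likely to fail, step 18: the vinylketene may be consumed by dimerization, or by acylating the product phenol, faster than it adds to the α-branched ynol ether, whose propargylic carbon carries a doubly ortho-substituted arene. Fallback, setting out from 8 and 20 and coming back at 34: the bridge–aryl bond would be taken out of the ring expansion. Cyclobutenone 8 would be heated in toluene with the small lactate-derived siloxyalkyne F1, made from commercial ethyl (S)-2-{[tert-butyl(dimethyl)silyl]oxy}propanoate by Kowalski ynolate formation (CH2Br2, LiTMP, then n-BuLi) and TIPSCl quench, to give the benzannulated phenol F2. Lactone 20 would be demethylated with BBr3 to the resorcinol lactone F3. Buffered TBAF would free F2 to the 2-hydroxybenzylic alcohol F4. A chiral BINOL-derived phosphoric acid would then dehydrate F4 to its ortho-quinone methide and guide Friedel–Crafts attack of an excess of F3 through C7′, its only free position, to give 34. In this variant the bridge configuration rests on catalyst control, and the minor epimer would be removed at 34.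

Second, step 16: the di-ortho-methoxy arylcopper reagent may transmetalate and substitute sluggishly, direct α-substitution to an aryl allene may compete with the 1,3-mode, and copper salts may racemize the bromoallene before it is consumed. Fallback, setting out from 22 and coming back at 24: the arylmagnesium chloride 22 would be transmetalated with ZnCl2 to the arylzinc chloride F5. F5 would be coupled in an enantioconvergent nickel-catalysed Negishi reaction (NiCl2·glyme, chiral pybox ligand of the sense that gives the R product, DME, −20 °C) with racemic 3-bromo-1-(trimethylsilyl)but-1-yne to give the silylalkyne F6. Buffered TBAF would then remove the trimethylsilyl group to give 24.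

Third, step 21: the acid-mediated formylation may be outrun by transacetalization or oligomerization of the pentahydroxy substrate or by acid-induced cleavage at the doubly benzylic bridge, and the quinone methide may hydrate or decompose during isolation. Fallback, setting out from 32 and coming back at 35: the carbon would be introduced earlier under chelation control. Casnati–Skattebøl ortho-formylation of the single free phenol of 32 (MgCl2, Et3N, paraformaldehyde, MeCN, reflux) would give the salicylaldehyde F7. Buffered TBAF followed by brief dilute acid would desilylate it and let the hydroxy aldehyde close to the di-O-methyl quinone methide F8. BBr3 at −78 °C would then cleave the two methyl ethers to give 35.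

**Further compounds**
F1 | step 18 | tert-butyl(dimethyl){[(2S)-4-{[tri(propan-2-yl)silyl]oxy}but-3-yn-2-yl]oxy}silane | C[C@H](O[Si](C)(C)C(C)(C)C)C#CO[Si](C(C)C)(C(C)C)C(C)C
F2 | step 18 | 5-[(2S,3R)-3-{[tert-butyl(dimethyl)silyl]oxy}butan-2-yl]-2-[(1S)-1-{[tert-butyl(dimethyl)silyl]oxy}ethyl]-4-methyl-3-{[tri(propan-2-yl)silyl]oxy}phenol | Oc1cc([C@H](C)[C@@H](C)O[Si](C)(C)C(C)(C)C)c(C)c(O[Si](C(C)C)(C(C)C)C(C)C)c1[C@H](C)O[Si](C)(C)C(C)(C)C
F3 | step 18 | (3R,4S)-6,8-dihydroxy-3,4,5-trimethyl-3,4-dihydro-1H-isochromen-1-one | Oc1cc(O)c(C)c2c1C(=O)O[C@H](C)[C@H]2C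
F4 | step 18 | 5-[(2S,3R)-3-hydroxybutan-2-yl]-2-[(1S)-1-hydroxyethyl]-4-methylbenzene-1,3-diol | Oc1cc([C@H](C)[C@@H](C)O)c(C)c(O)c1[C@H](C)O
F5 | step 16 | arylzinc chloride from 22 | COc1c([Zn]Cl)c(OC)c(C)c2c1C(=O)O[C@H](C)[C@H]2C
F6 | step 16 | (3R,4S)-6,8-dimethoxy-3,4,5-trimethyl-7-[(2R)-4-(trimethylsilyl)but-3-yn-2-yl]-3,4-dihydro-1H-isochromen-1-one | C[Si](C)(C)C#C[C@H](C)c1c(OC)c(C)c2c(c1OC)C(=O)O[C@H](C)[C@H]2C
F7 | step 21 | salicylaldehyde from 32 (formyl group at C8a, silyl and methyl ethers retained) | Oc1c(C=O)c([C@H](C)[C@@H](C)O[Si](C)(C)C(C)(C)C)c(C)c(O[Si](C(C)C)(C(C)C)C(C)C)c1[C@H](C)c2c(OC)c(C)c3c(c2OC)C(=O)O[C@H](C)[C@H]3C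
F8 | step 21 | 6′,8′-di-O-methyl ether of dicitrinone H | CC1=C2C(=CO[C@H](C)[C@H]2C)C(=O)C([C@H](C)c2c(OC)c(C)c3c(c2OC)C(=O)O[C@H](C)[C@H]3C)=C1O
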